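**Slow flask.** This chemistry crawls: autumn, charged like elm, shows 13.4% target after 6.00 h, with 72.6% of the starting material still present, so the question is what a long stay buys and what it costs.

the same everywhere: starting material 0.20 M

|  | coupling partner | second substrate | protic impurity | remark | time |
|---|---|---|---|---|---|
| autumn | 1.2 equiv | 1 equiv | 0.040 M | run made earlier |  |
| dusk | 0.60 equiv | 1 equiv | 0.040 M | run made earlier |  |
| summer | 2.4 equiv | 1 equiv | 0.040 M | run made earlier |  |
| winter | 1.2 equiv | 2 equiv | 0.040 M | run made earlier |  |
| maple | 1.20 equiv | 1.00 equiv (fed, over 4.80 h) | 0.0400 M | all but second substrate at the start; second substrate goes in evenly over 4.80 h, the run ends at 6.0 h | 6.0 h |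
| birch | 1.20 equiv | 1.00 equiv | 0.0400 M | one stirred flow tank at steady state, fed with the mixture as stated, mean residence time 6.0 h |  |
| elm | 1.20 equiv | 1.00 equiv | 0.0400 M | a closed flask charged with all of it at once and left for 6.0 h | 6.0 h |
| ash | 1.20 equiv | 1.00 equiv | 0.0400 M | one stirred flow tank at steady state, fed with the mixture as stated, mean residence time 60.0 h |  |

| run | time / h | target / % | starting material / % |
|---|---|---|---|
| autumn | 1.33 | 5.2 | 90.2 |
| autumn | 2.50 | 6.9 | 84.3 |
| autumn | 4.00 | 10.9 | 78.9 |
| autumn | 5.00 | 12.0 | 76.1 |
| autumn | 6.00 | 13.4 | 72.6 |
| dusk | 0.417 | 1.2 | 97.3 |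
| dusk | 1.33 | 2.4 | 92.2 |
| dusk | 2.00 | 3.6 | 89.3 |
| dusk | 3.00 | 6.1 | 84.7 |
| dusk | 5.00 | 7.5 | 80.0 |
| summer | 1.00 | 7.3 | 89.1 |
| summer | 2.00 | 11.3 | 81.9 |
| summer | 3.00 | 13.2 | 76.1 |
| summer | 4.00 | 16.5 | 72.6 |
| summer | 5.00 | 17.8 | 68.4 |
| winter | 0.417 | 2.0 | 96.1 |
| winter | 1.33 | 3.6 | 89.8 |
| winter | 2.00 | 6.4 | 87.2 |
| winter | 3.00 | 8.3 | 82.7 |
| winter | 5.00 | 12.2 | 74.8 |

(standard deviation of a reading: 0.5 percentage points)

* the set-up with the highest amount of target at the outlet or at the end, in percent of the starting material put in ("none" if the first two lie within 2 percentage points) (maple / birch / elm / ash / none)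
* amount of target at the outlet or at the end, in percent of the starting material put in, maple
* amount of target at the outlet or at the end, in percent of the starting material put in, birch
* amount of target at the outlet or at the end, in percent of the starting material put in, elm
* amount of target at the outlet or at the end, in percent of the starting material put in, ash

- the stated concentrations are those of everything mixed, before any reaction; amounts are the same in each set-up
- the numbers in the tables scatter by 0.5 percentage points (one standard deviation)
- the feed brings no volume worth counting
- the earlier runs were made in a closed, stirred flask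

**Main step.** Autumn's first reading gives target at a fraction 0.0391 h⁻¹ of the charge, and that pace held for 6.0 h gives 23.5%. At 5.00 h the target reads 7.5% in dusk, 12.0% in autumn and 17.8% in summer, so it climbs with coupling partner, while winter's 12.2% shows no gain from doubled second substrate.

**Side loss.** I add a second process, starting material lost minus target. At 5.00 h it reads 12.5% in dusk and 13.8% in summer, despite 0.60 equiv against 2.4 equiv of partner, so I take it as quenching by protic impurity, one for one. The impurity is then the limiting reagent of that step, and I carry the quench ceiling, the fraction of the charge it can consume, 20.0%. On this reading I expect the side loss of a long stay to remain under the ceiling, and the starting material that reacts beyond it to go to target.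

**Remaining slowing.** Autumn's last hour reads 0.0140 h⁻¹, a slowing in scattered readings that I leave unexplained. Elm has autumn's charge and winter read no gain from doubled second substrate, so I expect maple and elm near autumn, and ash, with a mean residence time ten times elm's time, above them, with 80.0% of the charge beyond the reach of the quench.

**The forecast.** It gives maple 13.2%, birch 9% (7% to 11%), elm 13.6% and ash 22% (10% to 34%): “Ash is the likely highest”.

**The result.** starting material + coupling partner → target (k = 0.200 M⁻¹ h⁻¹); second substrate + coupling partner → second product (k = 0.100 M⁻¹ h⁻¹); starting material + protic impurity → quenched substrate (k = 1.20 M⁻¹ h⁻¹); 2 coupling partner → homo dimer (k = 0.610 M⁻¹ h⁻¹); target → over-reaction product (k = 1.70 × 10⁻⁴ h⁻¹)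

Maple gives 13.1%, birch 10.6%, elm 12.9% and ash 25.9%, so ash leads. With the homo dimer step struck out, ash gives 41.9%. Ash holds 56.0% of its starting material, so its side loss is 18.1%, close under the ceiling of 20.0%. Birch keeps 78.7% and loses 10.6% to the side, about half of the ceiling.

The readings are simulated from invented constants, noise included.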